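## The problem

The target 34 is a heliangolide: a ten-membered carbocycle (C1–C10) with a 4Z trisubstituted alkene, a trans 1,10-epoxide and a trans-fused α-methylene-γ-butyrolactone (C12–O–C6, fused across C6–C7). C8 carries an isobutyrate and C9 a free hydroxyl. Six stereocentres must be set (1R,6R,7S,8S,9S,10R); C6–C9 are contiguous, with O8, O9 and C11 on the β face and O6 on the α face. Closing a ten-membered ring that holds two alkenes end to end is costly, so the mode of ring formation matters as much as the stereochemistry.

Stereocontrol can be relayed in one direction only. C9, set together with C8 by a reagent-controlled aldol, can later direct the epoxidation of the 1(10)-alkene and, through chelation, a reduction at C8. C8 is allylic to C7=C11 in any precursor of the C6–C7 bond and therefore decides which face of C7 is attacked. The C7=C11 geometry then relays to C6.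

The fragile parts are the α-methylene lactone (conjugate addition, base), the epoxide and the cyclodeca-1(10),4-diene (acid, transannular cyclisation), the Z C4=C5 bond (allylic ionisation) and the C8 ester next to a free C9 hydroxyl (acyl migration). Epoxide and ester are therefore installed last.

The feature that opens the key step is the C6 carbinol bonded to C7, which carries the C11(=C13)–C12 unit. This is a homoallylic alcohol whose carbinol carbon is also allylic to C4=C5, exactly the product pattern of a [2,3]-Wittig shift of an ether oxygen bridging C6 and C13.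

## Retrosynthesis

**Epoxide (C1–O and C10–O of 34, back to diene 33).** The epoxide is the most acid- and nucleophile-sensitive group and is made last. The free C9 hydroxyl of 33 assists a peracid, and the other two alkenes are deactivated (C4=C5 by the allylic lactone oxygen, C11=C13 by conjugation). The forward step must deliver oxygen to the peripheral face of the E 1(10)-alkene.

**Ester and C8 configuration (acyl–O8 bond of 33/32 back to alcohol 31; C8–H bond of 31 back to ketone 30 and alcohol 29).** The ring contraction below needs the C8 oxygen on the α face, the epimer of the target, so C8 is corrected once the ring exists. Oxidation to ketone 30 and chelation-controlled reduction through the C9 acetal oxygen re-set C8. Because O9 stays protected throughout, acylation of 31 needs no selection between two secondary hydroxyls. A direct invertive esterification of 29 would be two steps shorter, but it is a backside substitution at a ten-membered-ring carbon; it is kept as the fallback.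

**Lactone (C12–O6 acyl bond of 29/28, back to diol 25 and bis-silyl ether 24).** Oxidation of the primary allylic C12 alcohol in the presence of the C6 hydroxyl gives the lactone through the lactol. O8 stays silylated so that only the 6,12-lactone can close, and O9 stays as an acetal so that the allylic C9 carbinol is not oxidised.

**Key disconnection (C6–C7 of 24; retro-[2,3]-Wittig to the 13-membered ether 22).** Cutting C6–C7 while joining O to C13 and moving the alkene from C11=C13 to C7=C11 removes the ten-membered ring and both C6 and C7 stereocentres at once. Cuts at C7–C8, C8–C9 or C3–C4 each need an end-to-end C–C closure of the medium ring; this cut lets a low-strain macrocyclic ether pay the ring strain in a sigmatropic step. The forward reaction must metalate C6 (not C13 or C12), give the 6,7-anti relation (from the geometry with C13 trans to C8) and attack the correct face of C7. The last point fixes the design. A(1,3) strain with C12H2 holds H8 near the alkene plane, and the C8–O bond should lie anti to the incoming carbanion (Felkin–Anh-type). For the target's 8β oxygen this leads to the wrong C7 epimer; for the 8α silyl ether in 22 it leads to 7S.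

**Ether (C13–O of 22, back to hydroxy chloride 21 and PMB ether 20).** The macrocycle is closed by C–O alkylation, the easiest bond to form at high dilution, between a primary allylic alkoxide and a primary allylic chloride. Only the PMB group on O6 has to be removed beforehand.

**Trisubstituted alkene (C7=C11 of 20, back to allylic alcohol 18; C7–C11 of 18, back to aldehyde 14 and vinyl bromide 16).** An olefination with a phosphonate carrying the CH2OSi group would place a leaving group β to the carbanion. Instead a 2-metalated allyl silyl ether adds to the aldehyde, and chloride-induced allylic transposition moves the oxygen function from C7 to C13. This differentiates the two CH2O arms on C11 (silyl ether cis to C8, chloride trans) in two steps. The forward step must give C8 trans to the CH2Cl arm.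

**C8–C9 (of 14/13/12/11, back to enal 4 and imide 9).** A syn glycolate aldol sets C9 as in the target and C8 as the required epimer in one reagent-controlled step. The silyl group on O8 comes with the glycolate, and the free C9 hydroxyl of 11 is then capped as a THP acetal. The acetal is orthogonal to fluoride, cannot migrate, and is able to chelate. Weinreb amide 12 allows reduction to aldehyde 14.

**Starting materials.** Enal 4 comes from nerol 1, which supplies C1–C6, C10, C14, C15 and the Z C4=C5 bond, through PMB ether 2 and allylic oxidation. Imide 9 comes from glycolic acid 5 (through 6) and oxazolidinone 7. Vinyl bromide 16 comes from 2-bromoallyl alcohol 15.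

## Roads not taken

Alternative 1: The cut is C3–C4. Zinc would insert into a primary C3–I bond and Pd(PPh3)4 (zerovalent palladium) would couple the alkylzinc centre with a Z alkenyl C4–I bond of the same chain, closing the ring to A1, the C9 triethylsilyl ether of 34.
- Merits: the ring is made last with every stereocentre, the epoxide, the ester and the lactone in place, and only a desilylation follows. After ring closure this is far shorter than the chosen plan (one step against eight). The Z geometry of the alkenyl iodide is transferred unchanged.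
- Weak points: the C3–zinc centre sits two carbons from the epoxide, and the methylene lactone is exposed to organozinc and low-valent metal. Reductive elimination to a strained ten-membered ring must beat protodemetalation, β-hydride elimination and dimerisation. All six stereocentres would have to be built on an open chain with no ring to help.
- Comparison: the chosen plan is longer after the key step, but closes its macrocycle by O-alkylation and sets C6 and C7 in the ring-forming event.

Alternative 2: The cut is C8–C9. SmI2 (divalent samarium) would reduce a C9 enal carbonyl to a ketyl that adds to a C8 aldehyde carbonyl of the same chain, giving the cyclodecadiene 8,9-diol A2.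
- Merits: ring and both carbinol centres arise together, and cis-diols are the usual outcome of such couplings. A2 would carry the 8β,9β oxygens directly. This is a real advantage over the chosen plan, which carries C8 inverted through the ring contraction and spends three steps (18–20) to correct it.
- Weak points: the enal ketyl is delocalised and can couple through C1. Face selection relative to C7 is unproven. C6 and C7 must be set beforehand by separate chemistry. The diol must then be told apart for acylation at O8 only.
- Comparison: the chosen plan has to justify the extra C8 redox steps. It does so with a chelate-controlled reduction whose sense is predictable, and with a C8/C9 pair that is differentiated from the aldol onward.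

Alternative 3: The cut is C7–C8. Zinc or indium would insert into the C13–Br bond of a 2-(bromomethyl)butenolide unit, and the allylmetal would add through C7 to a C8 aldehyde, closing the ring and creating the C11=C13 methylene in A3 (free C8 hydroxyl, C9 silyl ether).
- Merits: the lactone, the exocyclic methylene and the ring come in one step, and the end game is only acylation and desilylation. In convergence and step count after ring closure this is the strongest of the three and better than the chosen plan.
- Weak points: two new stereocentres (C7, C8) are set in a medium-ring closure under several controllers that need not agree (C6 of the butenolide, the α-silyloxy C9 centre, the epoxide). The epoxide and an epimerisable α-silyloxy aldehyde must survive the metal. A wrong C8 epimer would again need correction.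
- Comparison: the chosen plan sets against this a ring closure with established geometric rules (alkene geometry to C6/C7, allylic C–O to the C7 face) and an unstrained macrocyclisation.

Key step: step 14

Assumption: carbons keep their germacrane numbers (C1–C15) also in open-chain intermediates, and the oxan-2-yl (THP) acetal carbon is carried as an undefined mixture of epimers.

## Route

Step 1
Reactants: 1 nerol
Product: 2 neryl 4-methoxybenzyl ether
Conditions: NaH, 4-methoxybenzyl chloride, THF/DMF, 0 °C → rt
Reagents that add atoms: 4-methoxybenzyl chloride COc1ccc(CCl)cc1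
Why: Williamson etherification of the primary allylic alkoxide; the PMB ether survives hydride, organolithium and base and is later removed oxidatively without touching silyl ethers or an allylic chloride.

Step 2
Reactants: 2 neryl 4-methoxybenzyl ether
Product: 4 (2E,6Z)-8-[(4-methoxybenzyl)oxy]-2,6-dimethylocta-2,6-dienal, via allylic alcohol 3 (not isolated)
Conditions: SeO2 (cat.), t-BuOOH, salicylic acid (cat.), CH2Cl2, rt; filter; then MnO2, CH2Cl2, rt
Reagents that add atoms: tert-butyl hydroperoxide CC(C)(C)OO (oxygen atom, passed on through catalytic SeO2 O=[Se]=O)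
Why: SeO2-catalysed allylic oxidation (ene reaction, then [2,3]-shift) attacks the E methyl group of the terminal trisubstituted alkene; MnO2 takes the allylic alcohol on to the E enal and leaves the Z alkene alone.

Step 3
Reactants: 5 glycolic acid
Product: 6 tert-butyldimethylsilyl [(tert-butyldimethylsilyl)oxy]acetate
Conditions: TBSCl (2.2 equiv), imidazole, DMF, rt
Reagents that add atoms: tert-butyldimethylsilyl chloride CC(C)(C)[Si](C)(C)Cl
Why: exhaustive silylation gives the silyl ether silyl ester, the usual entry to α-silyloxy acyl chlorides.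

Step 4
Reactants: 6 tert-butyldimethylsilyl [(tert-butyldimethylsilyl)oxy]acetate; 7 (S)-4-benzyloxazolidin-2-one
Product: 9 (S)-4-benzyl-3-{[(tert-butyldimethylsilyl)oxy]acetyl}oxazolidin-2-one, via silyloxyacetyl chloride 8 (not isolated)
Conditions: (COCl)2, DMF (cat.), CH2Cl2, 0 °C → rt; then 7 pre-treated with n-BuLi, THF, −78 °C
Reagents that add atoms: none
Why: oxalyl chloride with catalytic DMF converts the silyl ester directly into the acid chloride, which N-acylates the lithiated oxazolidinone.

Step 5
Reactants: 9 (S)-4-benzyl-3-{[(tert-butyldimethylsilyl)oxy]acetyl}oxazolidin-2-one; 4 (2E,6Z)-8-[(4-methoxybenzyl)oxy]-2,6-dimethylocta-2,6-dienal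
Product: 11 (4S)-4-benzyl-3-[(2S,3R,4E,8Z)-2-[(tert-butyldimethylsilyl)oxy]-3-hydroxy-10-[(4-methoxybenzyl)oxy]-4,8-dimethyldeca-4,8-dienoyl]oxazolidin-2-one, via dibutylboron Z-enolate 10 (not isolated)
Conditions: Bu2BOTf, Et3N, CH2Cl2, −78 → 0 °C; 4, −78 → 0 °C; then pH 7 buffer, MeOH, H2O2, 0 °C
Reagents that add atoms: none
Why: Evans syn aldol: the Z boron enolate reacts through a Zimmerman–Traxler chair on the face away from the benzyl group and sets C8 (2S) and C9 (3R) syn. C9 is the target configuration; C8 is deliberately its epimer, as the ring contraction requires.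

Step 6
Reactants: 11 aldol adduct
Product: 12 (2S,3R,4E,8Z)-2-[(tert-butyldimethylsilyl)oxy]-3-hydroxy-N-methoxy-10-[(4-methoxybenzyl)oxy]-N,4,8-trimethyldeca-4,8-dienamide
Conditions: MeNH(OMe)·HCl, AlMe3, CH2Cl2, −15 → 0 °C
Reagents that add atoms: N,O-dimethylhydroxylamine hydrochloride CNOC.Cl
Why: Weinreb transamidation by the aluminium amide, helped by the free β-hydroxyl, releases the auxiliary; the amide can later be reduced to the aldehyde without generating an alkoxide next to the C8 silyl ether.

Step 7
Reactants: 12 Weinreb amide
Product: 13 (2S,3R,4E,8Z)-2-[(tert-butyldimethylsilyl)oxy]-N-methoxy-10-[(4-methoxybenzyl)oxy]-N,4,8-trimethyl-3-(oxan-2-yloxy)deca-4,8-dienamide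
Conditions: 3,4-dihydro-2H-pyran, PPTS (cat.), CH2Cl2, rt
Reagents that add atoms: 3,4-dihydro-2H-pyran C1=COCCC1
Why: acid-catalysed acetalisation; the THP ether is inert to organolithiums and fluoride, cannot migrate as a silyl group would, can chelate zinc in step 19 and is removed under mild acid before the epoxide exists.

Step 8
Reactants: 13 THP-protected Weinreb amide
Product: 14 (2S,3R,4E,8Z)-2-[(tert-butyldimethylsilyl)oxy]-10-[(4-methoxybenzyl)oxy]-4,8-dimethyl-3-(oxan-2-yloxy)deca-4,8-dienal
Conditions: i-Bu2AlH, THF, −78 °C; Rochelle salt work-up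
Reagents that add atoms: none
Why: DIBAL-H reduction of a Weinreb amide stops at the chelated hemiaminal, which releases the α-silyloxy aldehyde on work-up without epimerisation.

Step 9
Reactants: 15 2-bromoprop-2-en-1-ol
Product: 16 [(2-bromoprop-2-en-1-yl)oxy](tert-butyl)dimethylsilane
Conditions: TBSCl, imidazole, CH2Cl2, 0 °C → rt
Reagents that add atoms: tert-butyldimethylsilyl chloride CC(C)(C)[Si](C)(C)Cl
Why: standard silylation of a primary alcohol.

Step 10
Reactants: 16 2-bromoallyl silyl ether; 14 aldehyde
Product: 18 (4R,5R,6E,10Z)-1,4-bis[(tert-butyldimethylsilyl)oxy]-12-[(4-methoxybenzyl)oxy]-6,10-dimethyl-2-methylidene-5-(oxan-2-yloxy)dodeca-6,10-dien-3-ol (C3 = future C7; both epimers), via vinyllithium 17 (not isolated)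
Conditions: t-BuLi (2 equiv), Et2O, −78 °C; 14, −78 °C; AcOH quench at −78 °C
Reagents that add atoms: none
Why: bromine–lithium exchange gives the 2-lithioallyl silyl ether, which adds to the aldehyde. The new carbinol centre need not be controlled because C7 becomes sp2 in step 11; the cold acidic quench prevents silyl transfer to the C7 alkoxide.

Step 11
Reactants: 18 allylic alcohol
Product: 20 (2E,4R,5R,6E,10Z)-4-[(tert-butyldimethylsilyl)oxy]-2-{[(tert-butyldimethylsilyl)oxy]methyl}-1-chloro-12-[(4-methoxybenzyl)oxy]-6,10-dimethyl-5-(oxan-2-yloxy)dodeca-2,6,10-triene, via C7 mesylate 19 (not isolated)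
Conditions: MsCl, Et3N, CH2Cl2, −40 °C; then LiCl, DMF, 0 °C → rt
Reagents that add atoms: lithium chloride [Li+].[Cl-]
Why: chloride displaces the allylic mesylate with allylic transposition (SN2′) at the unhindered methylene, since direct substitution at C7 is blocked by the neighbouring silyloxy carbon. In the transition state the small C7 substituent (H) eclipses the methylene, so C8 should end cis to C12 and trans to the new CH2Cl, the usual outcome when 2-substituted 1-alken-3-ols are transposed by halide.

Step 12
Reactants: 20 allylic chloride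
Product: 21 (2Z,6E,8R,9R,10E)-9-[(tert-butyldimethylsilyl)oxy]-11-{[(tert-butyldimethylsilyl)oxy]methyl}-12-chloro-3,7-dimethyl-8-(oxan-2-yloxy)dodeca-2,6,10-trien-1-ol
Conditions: DDQ, CH2Cl2/pH 7 buffer, 0 °C
Reagents that add atoms: none
Why: oxidative PMB cleavage (hydride abstraction from the electron-rich benzylic position) leaves silyl ethers, the THP acetal and the allylic chloride untouched.

Step 13
Reactants: 21 hydroxy chloride
Product: 22 (3Z,5R,6R,7E,11Z)-5-[(tert-butyldimethylsilyl)oxy]-3-{[(tert-butyldimethylsilyl)oxy]methyl}-7,11-dimethyl-6-(oxan-2-yloxy)-1-oxacyclotrideca-3,7,11-triene (ether oxygen between C6 and C13)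
Conditions: NaH, THF, 50 °C, syringe-pump addition to 2 mM
Reagents that add atoms: none
Why: intramolecular Williamson etherification of a primary allylic alkoxide with a primary allylic chloride; the 13-membered ring with three alkenes is nearly strain-free and slow addition suppresses oligomers.

Step 14
Reactants: 22 13-membered diallylic ether
Product: 24 (6R,7S,8R,9R)-8,12-bis[(tert-butyldimethylsilyl)oxy]-9-(oxan-2-yloxy)germacra-1(10)E,4Z,11(13)-trien-6-ol, via C6-lithiated ether 23 (not isolated)
Conditions: n-BuLi, THF, −78 → −20 °C; AcOH quench at −78 °C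
Reagents that add atoms: none
Why: n-BuLi removes a C6 proton (alpha to oxygen, allylic to C4=C5) to give 23, whose carbanion bonds to C7 through a five-membered envelope transition state while O–C13 breaks and C11=C13 forms; this is a [2,3]-Wittig sigmatropic shift, the known ring contraction of 13-membered diallylic ethers to germacradienols. The ten-membered carbocycle is closed by sigmatropic contraction inside the existing macrocycle (the array C6–O–C13–C11–C7 is excised), not by an end-to-end cyclisation. C6 relative to C7: with C13 trans to C8 on C7=C11 and the C5 vinyl group exo on the envelope, the shift should give the 6,7-anti relation that becomes the trans lactone. Face of C7: A(1,3) strain with C12H2 turns H8 toward the alkene plane, and the C8–OTBS bond, the best acceptor and the bulkiest group, lies anti to the incoming C6 (Felkin–Anh-type); for the 8R silyl ether used here that is the face leading to 7S, whereas the target's own 8β oxygen would direct to the other face. Regioselectivity needs metalation at C6 and not at C13 or C12: both of those are flanked by the fully substituted C11, a C13 anion could only bond to C4 with formation of a quaternary centre, and the silyl ether oxygen is a poor director. Low temperature and the cold quench suppress the [1,2]-shift and silyl transfer to the new C6 alkoxide.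

Step 15
Reactants: 24 ring-contracted alcohol
Product: 25 (6R,7S,8R,9R)-8-[(tert-butyldimethylsilyl)oxy]-9-(oxan-2-yloxy)germacra-1(10)E,4Z,11(13)-triene-6,12-diol
Conditions: HF·pyridine, pyridine, THF, 0 °C → rt
Reagents that add atoms: none
Why: buffered HF·pyridine cleaves the unhindered primary allylic silyl ether much faster than the hindered secondary one at C8; the THP acetal tolerates the buffered reagent.

Step 16
Reactants: 25 6,12-diol
Product: 28 (6R,7S,8R,9R)-8-[(tert-butyldimethylsilyl)oxy]-9-(oxan-2-yloxy)germacra-1(10)E,4Z,11(13)-trien-12,6-olide, via hydroxy enal 26 (not isolated), via lactol 27 (not isolated)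
Conditions: MnO2 (activated, excess), CH2Cl2, rt
Reagents that add atoms: none
Why: MnO2 oxidises the primary allylic alcohol to the enal, which the C6 hydroxyl traps as the lactol; further oxidation gives the α-methylene lactone. With O8 still silylated only the 6,12-lactone can form, and the trans fusion follows from the C6 and C7 configurations.

Step 17
Reactants: 28 silylated lactone
Product: 29 (6R,7R,8R,9R)-8-hydroxy-9-(oxan-2-yloxy)germacra-1(10)E,4Z,11(13)-trien-12,6-olide
Conditions: TBAF, AcOH (1:1), THF, 0 °C → rt
Reagents that add atoms: none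
Why: fluoride desilylation buffered with acetic acid, so that the freed C8 oxygen neither adds to the methylene lactone nor translactonises.

Step 18
Reactants: 29 8α-alcohol
Product: 30 (6R,7S,9R)-8-oxo-9-(oxan-2-yloxy)germacra-1(10)E,4Z,11(13)-trien-12,6-olide
Conditions: Dess–Martin periodinane, NaHCO3, CH2Cl2, 0 °C → rt
Reagents that add atoms: none
Why: Dess–Martin oxidation under buffered, non-basic conditions gives the α-alkoxy ketone; the C8 centre has done its work as controller of the ring contraction and is erased here.

Step 19
Reactants: 30 C8 ketone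
Product: 31 (6R,7R,8S,9R)-8-hydroxy-9-(oxan-2-yloxy)germacra-1(10)E,4Z,11(13)-trien-12,6-olide
Conditions: Zn(BH4)2, Et2O, −40 → −10 °C
Reagents that add atoms: none
Why: chelation-controlled reduction: zinc bridges the C8 carbonyl and the C9 acetal oxygen (Cram chelate) and hydride arrives from the side of H9. That is also the less hindered α face, opposite C11 and O9, so the 8,9-anti alcohol with the 8β hydroxyl of the target should result.

Step 20
Reactants: 31 8β-alcohol
Product: 32 (6R,7S,8S,9R)-8-(2-methylpropanoyloxy)-9-(oxan-2-yloxy)germacra-1(10)E,4Z,11(13)-trien-12,6-olide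
Conditions: (i-PrCO)2O, Et3N, DMAP (cat.), CH2Cl2, 0 °C → rt
Reagents that add atoms: 2-methylpropanoic anhydride CC(C)C(=O)OC(=O)C(C)C
Why: DMAP-catalysed acylation of the only free hydroxyl; O9 is still protected, so no regioselectivity question arises.

Step 21
Reactants: 32 THP-protected ester
Product: 33 (6R,7S,8S,9R)-9-hydroxy-8-(2-methylpropanoyloxy)germacra-1(10)E,4Z,11(13)-trien-12,6-olide
Conditions: AcOH/THF/H2O (4:2:1), 45 °C
Reagents that add atoms: none
Why: mild acid hydrolysis of the THP acetal; ester migration and transannular cyclisation of the diene are slow under these conditions.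

Step 22
Reactants: 33 diene alcohol
Product: 34 (1R,4Z,6R,7S,8S,9S,10R)-1,10-epoxy-9-hydroxy-8-(2-methylpropanoyloxy)germacra-4,11(13)-dien-12,6-olide (target)
Conditions: mCPBA, NaHCO3, CH2Cl2, 0 °C
Reagents that add atoms: 3-chloroperoxybenzoic acid OOC(=O)c1cccc(Cl)c1
Why: Prilezhaev epoxidation, hydrogen-bond assisted by the allylic C9 hydroxyl (Henbest effect) and delivered to the peripheral face of the E 1(10)-alkene, which should give the 1R,10R epoxide. C4=C5 is deactivated by the allylic lactone oxygen and C11=C13 by conjugation.

## Compound list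

1 | nerol, (2Z)-3,7-dimethylocta-2,6-dien-1-ol | CC(C)=CCC/C(C)=C\CO | starting material
2 | neryl 4-methoxybenzyl ether | COc1ccc(COC/C=C(/C)CCC=C(C)C)cc1 | intermediate
3 | (2E,6Z)-8-[(4-methoxybenzyl)oxy]-2,6-dimethylocta-2,6-dien-1-ol | COc1ccc(COC/C=C(/C)CC/C=C(\C)CO)cc1 | intermediate (not isolated)
4 | (2E,6Z)-8-[(4-methoxybenzyl)oxy]-2,6-dimethylocta-2,6-dienal | COc1ccc(COC/C=C(/C)CC/C=C(\C)C=O)cc1 | intermediate
5 | glycolic acid | OCC(=O)O | starting material
6 | tert-butyldimethylsilyl [(tert-butyldimethylsilyl)oxy]acetate | CC(C)(C)[Si](C)(C)OCC(=O)O[Si](C)(C)C(C)(C)C | intermediate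
7 | (S)-4-benzyloxazolidin-2-one | O=C1N[C@@H](Cc2ccccc2)CO1 | starting material
8 | [(tert-butyldimethylsilyl)oxy]acetyl chloride | CC(C)(C)[Si](C)(C)OCC(=O)Cl | intermediate (not isolated)
9 | (S)-4-benzyl-3-{[(tert-butyldimethylsilyl)oxy]acetyl}oxazolidin-2-one | CC(C)(C)[Si](C)(C)OCC(=O)N1[C@@H](Cc2ccccc2)COC1=O | intermediate
10 | dibutylboron Z-enolate of 9 | CCCCB(CCCC)O/C(=C\O[Si](C)(C)C(C)(C)C)N1[C@@H](Cc2ccccc2)COC1=O | intermediate (not isolated)
11 | (4S)-4-benzyl-3-[(2S,3R,4E,8Z)-2-[(tert-butyldimethylsilyl)oxy]-3-hydroxy-10-[(4-methoxybenzyl)oxy]-4,8-dimethyldeca-4,8-dienoyl]oxazolidin-2-one | COc1ccc(COC/C=C(/C)CC/C=C(\C)[C@@H](O)[C@H](O[Si](C)(C)C(C)(C)C)C(=O)N2[C@@H](Cc3ccccc3)COC2=O)cc1 | intermediate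
12 | (2S,3R,4E,8Z)-2-[(tert-butyldimethylsilyl)oxy]-3-hydroxy-N-methoxy-10-[(4-methoxybenzyl)oxy]-N,4,8-trimethyldeca-4,8-dienamide | COc1ccc(COC/C=C(/C)CC/C=C(\C)[C@@H](O)[C@H](O[Si](C)(C)C(C)(C)C)C(=O)N(C)OC)cc1 | intermediate
13 | (2S,3R,4E,8Z)-2-[(tert-butyldimethylsilyl)oxy]-N-methoxy-10-[(4-methoxybenzyl)oxy]-N,4,8-trimethyl-3-(oxan-2-yloxy)deca-4,8-dienamide | COc1ccc(COC/C=C(/C)CC/C=C(\C)[C@@H](OC2CCCCO2)[C@H](O[Si](C)(C)C(C)(C)C)C(=O)N(C)OC)cc1 | intermediate
14 | (2S,3R,4E,8Z)-2-[(tert-butyldimethylsilyl)oxy]-10-[(4-methoxybenzyl)oxy]-4,8-dimethyl-3-(oxan-2-yloxy)deca-4,8-dienal | COc1ccc(COC/C=C(/C)CC/C=C(\C)[C@@H](OC2CCCCO2)[C@H](O[Si](C)(C)C(C)(C)C)C=O)cc1 | intermediate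
15 | 2-bromoprop-2-en-1-ol | OCC(Br)=C | starting material
16 | [(2-bromoprop-2-en-1-yl)oxy](tert-butyl)dimethylsilane | C=C(Br)CO[Si](C)(C)C(C)(C)C | intermediate
17 | {3-[(tert-butyldimethylsilyl)oxy]prop-1-en-2-yl}lithium | [Li]C(=C)CO[Si](C)(C)C(C)(C)C | intermediate (not isolated)
18 | (4R,5R,6E,10Z)-1,4-bis[(tert-butyldimethylsilyl)oxy]-12-[(4-methoxybenzyl)oxy]-6,10-dimethyl-2-methylidene-5-(oxan-2-yloxy)dodeca-6,10-dien-3-ol (C3 epimers) | COc1ccc(COC/C=C(/C)CC/C=C(\C)[C@@H](OC2CCCCO2)[C@H](O[Si](C)(C)C(C)(C)C)C(O)C(=C)CO[Si](C)(C)C(C)(C)C)cc1 | intermediate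
19 | C3 (future C7) methanesulfonate of 18 | COc1ccc(COC/C=C(/C)CC/C=C(\C)[C@@H](OC2CCCCO2)[C@H](O[Si](C)(C)C(C)(C)C)C(OS(C)(=O)=O)C(=C)CO[Si](C)(C)C(C)(C)C)cc1 | intermediate (not isolated)
20 | (2E,4R,5R,6E,10Z)-4-[(tert-butyldimethylsilyl)oxy]-2-{[(tert-butyldimethylsilyl)oxy]methyl}-1-chloro-12-[(4-methoxybenzyl)oxy]-6,10-dimethyl-5-(oxan-2-yloxy)dodeca-2,6,10-triene | COc1ccc(COC/C=C(/C)CC/C=C(\C)[C@@H](OC2CCCCO2)[C@H](O[Si](C)(C)C(C)(C)C)/C=C(/CCl)CO[Si](C)(C)C(C)(C)C)cc1 | intermediate
21 | (2Z,6E,8R,9R,10E)-9-[(tert-butyldimethylsilyl)oxy]-11-{[(tert-butyldimethylsilyl)oxy]methyl}-12-chloro-3,7-dimethyl-8-(oxan-2-yloxy)dodeca-2,6,10-trien-1-ol | OC/C=C(/C)CC/C=C(\C)[C@@H](OC1CCCCO1)[C@H](O[Si](C)(C)C(C)(C)C)/C=C(/CCl)CO[Si](C)(C)C(C)(C)C | intermediate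
22 | (3Z,5R,6R,7E,11Z)-5-[(tert-butyldimethylsilyl)oxy]-3-{[(tert-butyldimethylsilyl)oxy]methyl}-7,11-dimethyl-6-(oxan-2-yloxy)-1-oxacyclotrideca-3,7,11-triene | O1C/C(CO[Si](C)(C)C(C)(C)C)=C/[C@@H](O[Si](C)(C)C(C)(C)C)[C@H](OC2CCCCO2)/C(C)=C/CC/C(C)=C\C1 | intermediate (key-step precursor)
23 | 22 lithiated at ring C13 (germacrane C6) | O1C/C(CO[Si](C)(C)C(C)(C)C)=C/[C@@H](O[Si](C)(C)C(C)(C)C)[C@H](OC2CCCCO2)/C(C)=C/CC/C(C)=C\C1[Li] | intermediate (not isolated)
24 | (6R,7S,8R,9R)-8,12-bis[(tert-butyldimethylsilyl)oxy]-9-(oxan-2-yloxy)germacra-1(10)E,4Z,11(13)-trien-6-ol | C=C(CO[Si](C)(C)C(C)(C)C)[C@@H]1[C@@H](O[Si](C)(C)C(C)(C)C)[C@H](OC2CCCCO2)/C(C)=C/CC/C(C)=C\[C@H]1O | intermediate (key-step product)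
25 | (6R,7S,8R,9R)-8-[(tert-butyldimethylsilyl)oxy]-9-(oxan-2-yloxy)germacra-1(10)E,4Z,11(13)-triene-6,12-diol | C=C(CO)[C@@H]1[C@@H](O[Si](C)(C)C(C)(C)C)[C@H](OC2CCCCO2)/C(C)=C/CC/C(C)=C\[C@H]1O | intermediate
26 | 12-aldehyde of 25 (6-hydroxy enal) | C=C(C=O)[C@@H]1[C@@H](O[Si](C)(C)C(C)(C)C)[C@H](OC2CCCCO2)/C(C)=C/CC/C(C)=C\[C@H]1O | intermediate (not isolated)
27 | 6,12-lactol of 26 (C12 epimers) | C=C1C(O)O[C@@H]2/C=C(/C)CC/C=C(\C)[C@@H](OC3CCCCO3)[C@H](O[Si](C)(C)C(C)(C)C)[C@@H]12 | intermediate (not isolated)
28 | (6R,7S,8R,9R)-8-[(tert-butyldimethylsilyl)oxy]-9-(oxan-2-yloxy)germacra-1(10)E,4Z,11(13)-trien-12,6-olide | C=C1C(=O)O[C@@H]2/C=C(/C)CC/C=C(\C)[C@@H](OC3CCCCO3)[C@H](O[Si](C)(C)C(C)(C)C)[C@@H]12 | intermediate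
29 | (6R,7R,8R,9R)-8-hydroxy-9-(oxan-2-yloxy)germacra-1(10)E,4Z,11(13)-trien-12,6-olide | C=C1C(=O)O[C@@H]2/C=C(/C)CC/C=C(\C)[C@@H](OC3CCCCO3)[C@H](O)[C@@H]12 | intermediate
30 | (6R,7S,9R)-8-oxo-9-(oxan-2-yloxy)germacra-1(10)E,4Z,11(13)-trien-12,6-olide | C=C1C(=O)O[C@@H]2/C=C(/C)CC/C=C(\C)[C@@H](OC3CCCCO3)C(=O)[C@@H]12 | intermediate
31 | (6R,7R,8S,9R)-8-hydroxy-9-(oxan-2-yloxy)germacra-1(10)E,4Z,11(13)-trien-12,6-olide | C=C1C(=O)O[C@@H]2/C=C(/C)CC/C=C(\C)[C@@H](OC3CCCCO3)[C@@H](O)[C@@H]12 | intermediate
32 | (6R,7S,8S,9R)-8-(2-methylpropanoyloxy)-9-(oxan-2-yloxy)germacra-1(10)E,4Z,11(13)-trien-12,6-olide | C=C1C(=O)O[C@@H]2/C=C(/C)CC/C=C(\C)[C@@H](OC3CCCCO3)[C@@H](OC(=O)C(C)C)[C@@H]12 | intermediate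
33 | (6R,7S,8S,9R)-9-hydroxy-8-(2-methylpropanoyloxy)germacra-1(10)E,4Z,11(13)-trien-12,6-olide | C=C1C(=O)O[C@@H]2/C=C(/C)CC/C=C(\C)[C@@H](O)[C@@H](OC(=O)C(C)C)[C@@H]12 | intermediate
34 | (1R,4Z,6R,7S,8S,9S,10R)-1,10-epoxy-9-hydroxy-8-(2-methylpropanoyloxy)germacra-4,11(13)-dien-12,6-olide | C=C1C(=O)O[C@@H]2/C=C(/C)CC[C@H]3O[C@]3(C)[C@@H](O)[C@@H](OC(=O)C(C)C)[C@@H]12 | target

## Step count and least certain steps

Total step count: 22. Longest linear sequence: 19 steps (1, 2, 5–8, 10–22, from nerol 1).

**Step 14 (key step).** Two things can go wrong. Metalation may occur at C13 or C12 instead of C6, which would lead to loss of the C8 silyloxy group by 1,4-elimination or to a [1,2]-shift; both positions are allylic and alpha to oxygen, and only sterics and the impossibility of a productive shift speak against them. Face selection at C7 may also be incomplete, because the Felkin–Anh-type argument is carried over from open-chain [2,3]-shifts into a macrocycle.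
- Fallback (sets out from 21, returns at 24, and also bypasses step 13): oxidise the C6 hydroxyl of 21 with MnO2 to the Z chloro enal F1, then treat with CrCl2 (divalent chromium chloride) at high dilution. The allylchromium formed from the C13 chloride adds to the C6 aldehyde through C7 (Nozaki–Hiyama-type allylation). This forms the same C6–C7 bond with the same shift of the alkene to C11=C13 and should give 24 with the anti relation from a chair transition state. Its face selectivity relative to C8 and the stability of the Z enal would have to be established.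

**Step 11.** The C7=C11 geometry may be eroded, because the two CH2O arms on C11 are similar in size and chloride can re-enter by repeated SN2′ exchange.
- Fallback (sets out from 18, returns at 20): acetylate 18 to the C7 acetate F2; rearrange with PdCl2(MeCN)2 (divalent palladium, catalytic), a suprafacial [3,3]-shift through a chair that places C8 equatorial, to the primary allylic acetate F3; cleave with K2CO3 in MeOH to the primary allylic alcohol F4; chlorinate with PPh3 and N-chlorosuccinimide to 20.

**Step 19 (with step 18).** Ketone 30 may enolise toward C7, which would epimerise C7 or move the C11=C13 double bond into conjugation; C7–H is alpha to the ketone and allylic to the methylene lactone. Chelation through the bulky acetal oxygen may also be incomplete, which would return the 8α alcohol.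
- Fallback (sets out from 29, returns at 32): Mitsunobu esterification of 29 with 2-methylpropanoic acid (PPh3, DIAD), which installs the ester with inversion at C8 in one step and makes no new compound (F0). Its own risk is elimination, since backside attack at a ten-membered-ring carbon is slow.

**Step 22.** Face selection may be poor if the ring reacts through the conformer with C14 turned to the other face, and some epoxidation of C4=C5 may compete.
- Fallback (sets out from 33, returns at 34): form the bromohydrin F5 with N-bromosuccinimide in aqueous THF (bromonium ion on the peripheral face, water at the tertiary C10 from the opposite face), then close the ring with Ag2O. This places the epoxide oxygen on the face opposite to the one a peracid attacks.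

## Further compounds

F1 | step 14 | (2Z,6E,8R,9R,10E)-9-[(tert-butyldimethylsilyl)oxy]-11-{[(tert-butyldimethylsilyl)oxy]methyl}-12-chloro-3,7-dimethyl-8-(oxan-2-yloxy)dodeca-2,6,10-trienal | O=C/C=C(/C)CC/C=C(\C)[C@@H](OC1CCCCO1)[C@H](O[Si](C)(C)C(C)(C)C)/C=C(/CCl)CO[Si](C)(C)C(C)(C)C
F2 | step 11 | C3 (future C7) acetate of 18 | COc1ccc(COC/C=C(/C)CC/C=C(\C)[C@@H](OC2CCCCO2)[C@H](O[Si](C)(C)C(C)(C)C)C(OC(C)=O)C(=C)CO[Si](C)(C)C(C)(C)C)cc1
F3 | step 11 | primary allylic acetate (acetoxy in place of chlorine in 20) | COc1ccc(COC/C=C(/C)CC/C=C(\C)[C@@H](OC2CCCCO2)[C@H](O[Si](C)(C)C(C)(C)C)/C=C(/COC(C)=O)CO[Si](C)(C)C(C)(C)C)cc1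
F4 | step 11 | primary allylic alcohol (hydroxyl in place of chlorine in 20) | COc1ccc(COC/C=C(/C)CC/C=C(\C)[C@@H](OC2CCCCO2)[C@H](O[Si](C)(C)C(C)(C)C)/C=C(/CO)CO[Si](C)(C)C(C)(C)C)cc1
F0 | step 19 | none | none
F5 | step 22 | (1S,4Z,6R,7S,8S,9S,10R)-1-bromo-9,10-dihydroxy-8-(2-methylpropanoyloxy)germacra-4,11(13)-dien-12,6-olide | C=C1C(=O)O[C@@H]2/C=C(/C)CC[C@H](Br)[C@](C)(O)[C@@H](O)[C@@H](OC(=O)C(C)C)[C@@H]12
A1 | alternative 1 | C9 triethylsilyl ether of 34 | C=C1C(=O)O[C@@H]2/C=C(/C)CC[C@H]3O[C@]3(C)[C@@H](O[Si](CC)(CC)CC)[C@@H](OC(=O)C(C)C)[C@@H]12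
A2 | alternative 2 | 6,12-bis-O-(tert-butyldimethylsilyl)germacra-1(10)E,4Z,11(13)-triene-6α,8β,9β,12-tetrol | C=C(CO[Si](C)(C)C(C)(C)C)[C@@H]1[C@H](O)[C@H](O)/C(C)=C/CC/C(C)=C\[C@H]1O[Si](C)(C)C(C)(C)C
A3 | alternative 3 | 8-de(2-methylpropanoyl) 34 as its C9 tert-butyldimethylsilyl ether | C=C1C(=O)O[C@@H]2/C=C(/C)CC[C@H]3O[C@]3(C)[C@@H](O[Si](C)(C)C(C)(C)C)[C@@H](O)[C@@H]12
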